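**Strategy**

Ring C is disconnected at C2–C3 and O1–C8a, which splits the flavanone into the ring B aldehyde, whose C=O becomes C2–O1, and a ring A 2-fluoroaryl methyl ketone holding C3–C4–C4a–C8a. The key step exploits that the C4 carbonyl both turns C3 into an enol nucleophile and, being ortho to C8a, activates a fluoride there for substitution: a catalytic asymmetric Mukaiyama aldol sets C2 and forms C2–C3, and a fluoride relay then closes O1–C8a by intramolecular SNAr in the same flask. The precursor is the trimethylsilyl enol ether of the 2-fluoroacetophenone; its silyl group and ring fluorine leave together as Me3SiF.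

Key step: step 6

Assumption: compounds 1, 4 and 6 are purchased, and the (R)-tryptophan-derived oxazaborolidinone is taken to stack its indole on the Re face of the boron-bound aryl aldehyde so that the Si face reacts (giving the (S)-carbinol); should a model aldol show the opposite sense, the (S)-tryptophan-derived catalyst is used.

**Route**

Step 1
Reactants: 1 3-bromo-4,5-dihydroxybenzaldehyde
Product: 2 3-bromo-5-hydroxy-4-methoxybenzaldehyde
Conditions: MeI (1.05 equiv), Li2CO3 (1.1 equiv), DMF, 45 °C
Reagents that add atoms: iodomethane, CI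
Why: The 4-OH (para to the formyl group, ortho to bromine) is much the more acidic phenol, so the weak base should form only that phenoxide and the Williamson ether synthesis should methylate O4 selectively.

Step 2
Reactants: 2 3-bromo-5-hydroxy-4-methoxybenzaldehyde
Product: 3 3-bromo-4-methoxy-5-(methoxymethoxy)benzaldehyde
Conditions: MOMCl, i-Pr2NEt, CH2Cl2, 0 °C → rt
Reagents that add atoms: chloromethyl methyl ether, COCCl
Why: O-alkylation of the remaining phenol with an α-chloro ether (methoxymethyl ether formation) masks it as a base- and fluoride-stable acetal.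

Step 3
Reactants: 3 3-bromo-4-methoxy-5-(methoxymethoxy)benzaldehyde, 4 4,4,5,5-tetramethyl-2-(3-methylbut-2-en-1-yl)-1,3,2-dioxaborolane
Product: 5 4-methoxy-3-(methoxymethoxy)-5-(3-methylbut-2-en-1-yl)benzaldehyde
Conditions: Pd(dppf)Cl2·CH2Cl2 (5 mol %), K3PO4, THF/H2O, 70 °C
Reagents that add atoms: none
Why: Suzuki–Miyaura coupling of the aryl bromide with the allylic boronate; with the chelating diphosphine the allyl–palladium intermediate should equilibrate and reductively eliminate at the unhindered CH2 terminus to give the linear prenyl arene, and the aldehyde and acetal tolerate the mild base.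

Step 4
Reactants: 6 1-(2-fluoro-4-hydroxyphenyl)ethan-1-one
Product: 7 1-[2-fluoro-4-(methoxymethoxy)phenyl]ethan-1-one
Conditions: MOMCl, i-Pr2NEt, CH2Cl2, 0 °C → rt
Reagents that add atoms: chloromethyl methyl ether, COCCl
Why: Methoxymethyl ether formation keeps the para oxygen from becoming a phenoxide, which would shut down the later substitution at the fluorinated carbon.

Step 5
Reactants: 7 1-[2-fluoro-4-(methoxymethoxy)phenyl]ethan-1-one
Product: 9 {[1-(2-fluoro-4-(methoxymethoxy)phenyl)ethenyl]oxy}trimethylsilane, via lithium enolate 8 (not isolated)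
Conditions: LiHMDS, THF, −78 °C; then TMSCl, −78 → 0 °C; non-aqueous work-up (pentane, filtration)
Reagents that add atoms: chlorotrimethylsilane, C[Si](C)(C)Cl
Why: Kinetic deprotonation of the methyl ketone and O-silylation of the lithium enolate (silyl enol ether formation) should proceed cleanly at low temperature, where the aryl fluoride and the acetal are inert to the amide base.

Step 6
Reactants: 9 {[1-(2-fluoro-4-(methoxymethoxy)phenyl)ethenyl]oxy}trimethylsilane, 5 4-methoxy-3-(methoxymethoxy)-5-(3-methylbut-2-en-1-yl)benzaldehyde
Product: 12 (2S)-7-(methoxymethoxy)-2-[4-methoxy-3-(methoxymethoxy)-5-(3-methylbut-2-en-1-yl)phenyl]-2,3-dihydro-4H-chromen-4-one, via silyl ether aldol adduct 10 (not isolated), via tetrabutylammonium alkoxide 11 (not isolated)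
Conditions: (4R)-2-butyl-4-(1H-indol-3-ylmethyl)-3-tosyl-1,3,2-oxazaborolidin-5-one (20 mol %, preformed from N-tosyl-(R)-tryptophan and BuB(OH)2), EtCN, −78 °C; then Bu4N[Ph3SiF2] (0.4 equiv), DMF, −78 → 0 °C
Reagents that add atoms: none
Why: A Mukaiyama aldol addition under chiral boron Lewis acid catalysis joins the enol silane carbon (C3) to the aldehyde carbon (C2) and passes the silyl group to the aldehyde oxygen (the future O1) to give 10; fluoride then cleaves the O–Si bond, and alkoxide 11 attacks the fluorine-bearing C8a ortho to the ketone by addition–elimination through an anionic σ-adduct stabilised as the C4 enolate, expelling fluoride, which desilylates the next molecule of 10, so substoichiometric fluoride should carry the relay and Me3SiF is the only by-product. The closest known reaction types are the oxazaborolidinone-catalysed Mukaiyama aldol of aryl methyl ketone enol silanes with aldehydes and the fluoride-promoted SNAr of silyl ethers or alkoxides on ortho-acyl fluoroarenes. Ring C closes in a 6-exo-trig mode (taking the C8–C8a arene bond as the exocyclic π bond) by O1 attacking sp2 C8a. The C2 stereocentre is set in the aldol stage by the catalyst, whose indole covers one face of the boron-bound aldehyde so that the enol silane adds to the Si face, and no bond to C2 is made or broken in the substitution stage, so the (S) configuration should pass unchanged into 12. The step needs ring closure to outrun retro-aldol cleavage and E1cB loss of the oxygen from 11, which the ortho-acyl activation, the six-membered transition state, the low temperature and the absence of stoichiometric base should favour. It also needs the flavanone to resist base-induced opening to the chalcone, which the merely catalytic level of alkoxide and fluoride should secure.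

Step 7
Reactants: 12 (2S)-7-(methoxymethoxy)-2-[4-methoxy-3-(methoxymethoxy)-5-(3-methylbut-2-en-1-yl)phenyl]-2,3-dihydro-4H-chromen-4-one
Product: 13 erylatissin C, (2S)-7-hydroxy-2-[3-hydroxy-4-methoxy-5-(3-methylbut-2-en-1-yl)phenyl]-2,3-dihydro-4H-chromen-4-one
Conditions: HCl (2 M aq), MeOH/THF, 40 °C
Reagents that add atoms: none
Why: Acid-catalysed acetal methanolysis should free both phenols; the prenyl group sits next to OMe and not OH, so no chroman can form, and the base-type retro-oxa-Michael opening that racemises flavanones does not operate in dilute acid.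

**Compound list**

1 | 3-bromo-4,5-dihydroxybenzaldehyde | O=Cc1cc(O)c(O)c(Br)c1 | starting material
2 | 3-bromo-5-hydroxy-4-methoxybenzaldehyde | COc1c(O)cc(C=O)cc1Br | intermediate
3 | 3-bromo-4-methoxy-5-(methoxymethoxy)benzaldehyde | COCOc1cc(C=O)cc(Br)c1OC | intermediate
4 | 4,4,5,5-tetramethyl-2-(3-methylbut-2-en-1-yl)-1,3,2-dioxaborolane | CC(C)=CCB1OC(C)(C)C(C)(C)O1 | starting material
5 | 4-methoxy-3-(methoxymethoxy)-5-(3-methylbut-2-en-1-yl)benzaldehyde | COCOc1cc(C=O)cc(CC=C(C)C)c1OC | intermediate
6 | 1-(2-fluoro-4-hydroxyphenyl)ethan-1-one | CC(=O)c1ccc(O)cc1F | starting material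
7 | 1-[2-fluoro-4-(methoxymethoxy)phenyl]ethan-1-one | CC(=O)c1ccc(OCOC)cc1F | intermediate
8 | lithium 1-[2-fluoro-4-(methoxymethoxy)phenyl]ethen-1-olate | [Li]OC(=C)c1ccc(OCOC)cc1F | intermediate
9 | {[1-(2-fluoro-4-(methoxymethoxy)phenyl)ethenyl]oxy}trimethylsilane | C=C(O[Si](C)(C)C)c1ccc(OCOC)cc1F | intermediate
10 | (3S)-1-[2-fluoro-4-(methoxymethoxy)phenyl]-3-[4-methoxy-3-(methoxymethoxy)-5-(3-methylbut-2-en-1-yl)phenyl]-3-[(trimethylsilyl)oxy]propan-1-one | COc1c(OCOC)cc([C@H](CC(=O)c2ccc(OCOC)cc2F)O[Si](C)(C)C)cc1CC=C(C)C | intermediate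
11 | tetrabutylammonium (1S)-3-[2-fluoro-4-(methoxymethoxy)phenyl]-1-[4-methoxy-3-(methoxymethoxy)-5-(3-methylbut-2-en-1-yl)phenyl]-3-oxopropan-1-olate | CCCC[N+](CCCC)(CCCC)CCCC.COc1c(OCOC)cc([C@H](CC(=O)c2ccc(OCOC)cc2F)[O-])cc1CC=C(C)C | intermediate
12 | (2S)-7-(methoxymethoxy)-2-[4-methoxy-3-(methoxymethoxy)-5-(3-methylbut-2-en-1-yl)phenyl]-2,3-dihydro-4H-chromen-4-one | COc1c(OCOC)cc([C@@H]2CC(=O)c3ccc(OCOC)cc3O2)cc1CC=C(C)C | intermediate
13 | erylatissin C, (2S)-7-hydroxy-2-[3-hydroxy-4-methoxy-5-(3-methylbut-2-en-1-yl)phenyl]-2,3-dihydro-4H-chromen-4-one | COc1c(O)cc([C@@H]2CC(=O)c3ccc(O)cc3O2)cc1CC=C(C)C | target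

**Step count and risks**

Total steps: 7. Longest linear sequence: 5 steps (steps 1, 2, 3, 6, 7); the ring A branch (steps 4, 5) joins at step 6.

Steps most likely to fail:

1. Step 6. The desilylated alkoxide may fragment by retro-aldol or lose its oxygen by E1cB elimination faster than it closes the ring. Facial selectivity in the aldol stage may be poor with this electron-rich aldehyde. The product may also lose enantiomeric purity through base-induced opening to the chalcone and reclosure. Fallback, setting out from aldehyde 5 and coming back at compound 12: 2,4-dihydroxyacetophenone is selectively protected at the non-chelated 4-OH (MOMCl, K2CO3, acetone) to give 1-[2-hydroxy-4-(methoxymethoxy)phenyl]ethan-1-one F1. Claisen–Schmidt condensation of this ketone with 5 (KOH, EtOH/H2O, rt) should give the (E)-2'-hydroxychalcone F2. Intramolecular oxa-Michael addition (NaOAc, EtOH, reflux) should give the racemic bis(methoxymethyl) flavanone F3. Preparative HPLC on an amylose tris(3,5-dimethylphenylcarbamate) phase should then deliver the (S)-enantiomer, which is compound 12, while the (R)-enantiomer F4 is returned to the base equilibration; the route continues with step 7.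

2. Step 3. Carbon–carbon bond formation may occur at the dimethyl-substituted terminus of the allyl–palladium intermediate (branched 1,1-dimethylallyl isomer), and protodeboronation of the allylic boronate may compete. Fallback, setting out from bromide 3 and coming back at aldehyde 5: the aldehyde is masked (HC(OMe)3, MeOH, pyridinium p-toluenesulfonate cat., rt) as 1-bromo-5-(dimethoxymethyl)-2-methoxy-3-(methoxymethoxy)benzene F5. Bromine–lithium exchange (n-BuLi, THF, −78 °C) gives the aryllithium F6. Transmetalation with CuBr·SMe2 and SN2 alkylation with 1-bromo-3-methylbut-2-ene at the primary carbon should give 5-(dimethoxymethyl)-2-methoxy-1-(methoxymethoxy)-3-(3-methylbut-2-en-1-yl)benzene F7. Mild acetal hydrolysis (pyridinium p-toluenesulfonate, acetone/H2O, rt) should return 5 with the methoxymethyl ether intact.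

3. Step 7. Protic acid may add methanol, water or HCl across the trisubstituted alkene (Markovnikov addition) during the time needed to cleave both acetals, and prolonged heating in acid may erode the C2 configuration through enolisation and ring opening. Fallback, setting out from 12 and coming back at 13: aprotic silyl transfer with TMSOTf and 2,2'-bipyridyl (CH2Cl2, 0 °C) should convert both aryl methoxymethyl ethers, through N-(methoxymethyl)bipyridinium salts, into the bis(trimethylsilyl) ether F8 without exposing the alkene to a Brønsted acid. Neutral hydrolysis (H2O/THF, pH 7 buffer, rt) then frees the two phenols to give 13.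

**Further compounds**

F1 | step 6 | 1-[2-hydroxy-4-(methoxymethoxy)phenyl]ethan-1-one | CC(=O)c1ccc(OCOC)cc1O
F2 | step 6 | (2E)-1-[2-hydroxy-4-(methoxymethoxy)phenyl]-3-[4-methoxy-3-(methoxymethoxy)-5-(3-methylbut-2-en-1-yl)phenyl]prop-2-en-1-one | COc1c(OCOC)cc(/C=C/C(=O)c2ccc(OCOC)cc2O)cc1CC=C(C)C
F3 | step 6 | racemic 7-(methoxymethoxy)-2-[4-methoxy-3-(methoxymethoxy)-5-(3-methylbut-2-en-1-yl)phenyl]-2,3-dihydro-4H-chromen-4-one | COc1c(OCOC)cc(C2CC(=O)c3ccc(OCOC)cc3O2)cc1CC=C(C)C
F4 | step 6 | (2R)-7-(methoxymethoxy)-2-[4-methoxy-3-(methoxymethoxy)-5-(3-methylbut-2-en-1-yl)phenyl]-2,3-dihydro-4H-chromen-4-one | COc1c(OCOC)cc([C@H]2CC(=O)c3ccc(OCOC)cc3O2)cc1CC=C(C)C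
F5 | step 3 | 1-bromo-5-(dimethoxymethyl)-2-methoxy-3-(methoxymethoxy)benzene | COC(OC)c1cc(Br)c(OC)c(OCOC)c1
F6 | step 3 | [5-(dimethoxymethyl)-2-methoxy-3-(methoxymethoxy)phenyl]lithium | COC(OC)c1cc([Li])c(OC)c(OCOC)c1
F7 | step 3 | 5-(dimethoxymethyl)-2-methoxy-1-(methoxymethoxy)-3-(3-methylbut-2-en-1-yl)benzene | COC(OC)c1cc(CC=C(C)C)c(OC)c(OCOC)c1
F8 | step 7 | (2S)-2-[4-methoxy-5-(3-methylbut-2-en-1-yl)-3-[(trimethylsilyl)oxy]phenyl]-7-[(trimethylsilyl)oxy]-2,3-dihydro-4H-chromen-4-one | COc1c(O[Si](C)(C)C)cc([C@@H]2CC(=O)c3ccc(O[Si](C)(C)C)cc3O2)cc1CC=C(C)C
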